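**Abbreviation.** LF = the C6 radical of compound 19, i.e. (2R,3S,4S)-3,7,8-tris(benzyloxy)-2-[3,4-bis(benzyloxy)phenyl]-4-[(tert-butyldimethylsilyl)oxy]chroman-6-yl (2,3-cis, 3,4-trans).

**Assumption.** The diene ligand (R,R)-Ph-bod* is taken to deliver the aryl group to the α-re face of the s-trans enal 23, the face it selects on 2-cyclohexenone; if a test on 23 shows the opposite sense, the (S,S) ligand is used in step 17 and nothing else changes.

## Analysis of the target

The target is a dimer of two 2-arylchroman (flavan) units joined by one C–C bond from C4 of the upper unit to C6 of ring A of the lower unit. The upper unit is a flavan-3-ol with a 7,8-dihydroxylated ring A and a catechol ring B. Its three contiguous stereocentres are (2R,3R,4R): ring B at C2, the C3 hydroxyl and the lower flavanyl group at C4 all lie on one face of ring C (2,3-cis, 3,4-cis). The lower unit is a flavan-3,4-diol with the same oxygenation pattern and (2R,3R,4S) configuration, 2,3-cis but 3,4-trans. The molecule carries eight phenolic hydroxyls in catechol and pyrogallol-type arrays that oxidise easily; the lower C4 hydroxyl is benzylic and para to the 7-oxygen, so it ionises in acid, and the doubly benzylic interflavan bond is also acid-labile. The main difficulty is the all-cis upper triad: a cationic arylation at C4 of a preformed flavan delivers the aryl group trans to the C3 oxygen, and neither triad can direct the other across the biaryl-type link. The strategy rests on the O1–C8a aryl ether bond of upper ring C: cutting it touches no stereocentre and leaves an open C2–C3–C4 chain that can be built by acyclic stereocontrol and closed with retention at C2.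

## Retrosynthetic reasoning

**34 to 33 to 32 (protecting groups).** All phenols and the two C3 hydroxyls are carried as benzyl ethers, and the lower C4 hydroxyl as a silyl ether. A benzyl ether at lower C4 is excluded because hydrogenolysis would cut the benzylic C4–O bond itself. The silyl group shields that bond while the benzyl groups are removed (32 to 33) and is taken off last by fluoride-mediated desilylation (33 to 34).

**32 to 31 (O1–C8a of upper ring C).** This is the central cut. Cutting C4–C6(lower) instead would call for an ionic coupling that gives 3,4-trans. Cutting O1–C2 would mean substitution at an electron-rich benzylic carbon, with the risk of ionisation. The O1–C8a cut breaks no bond to C2, C3 or C4, so the forward C–O coupling of the C2 hydroxyl of 31 with the ring A bromide only has to be chemoselective. This is secured by the benzyl ether on the C3 oxygen, which blocks the five-membered alternative.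

**31 to 30 and 17 (C2–ring B).** A retentive closure needs the C2 hydroxyl and the C3 benzyloxy group syn in the open chain. Chelation-controlled addition of the aryl Grignard reagent 17 to the α-benzyloxy aldehyde 30 gives exactly this syn relationship. The reverse order, hydride addition to the corresponding aryl ketone under chelation, would give the anti alcohol and hence a 2,3-trans flavan, so ring B, not hydrogen, must be the incoming group.

**30 to 24 (C3–O).** C4 carries two aryl groups of similar size and cannot direct a reaction at C3, so the C3 oxygen is introduced under catalyst control by α-aminoxylation of aldehyde 24 (via 25 and 26). The resulting diol 27 is converted to the benzylidene acetal 28, whose regioselective reductive opening places the benzyl group on the secondary oxygen (29). Oxidation returns the aldehyde 30.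

**24 to 23 and 6 (C4–ring A).** The diarylmethine centre is cut at the bond to upper ring A. A rhodium–diene catalysed conjugate addition of boronic acid 6 to enal 23 sets C4 under catalyst control. It also brings in the ortho bromine needed for the ring closure, and it uses the simple fragment, not the lower unit, in excess.

**23 to 20 to 19 (C6 side chain).** The three-carbon chain is attached at C6 of the finished lower flavan 19. This position is para to the ring oxygen and ortho to the 7-benzyloxy group and is therefore the most nucleophilic carbon of the molecule. Bromination gives 20, and bromine–lithium exchange followed by vinylogous formylation with 21 gives 23.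

**19 to 18 to 16 and 17; 16 to 13 to 11 and 5 (lower unit).** The lower ring C is opened at the same O1–C8a bond, so that the closure is rehearsed early on a simpler substrate. The open chain 18 comes from the same chelation-controlled addition of 17, here to aldehyde 16. The C3–C4 bond of 16 goes back to a syn glycolate aldol between imide 11 and aldehyde 5 (13), followed by amide exchange (14), silylation (15) and reduction. The syn aldol becomes 3,4-trans in the ring, and the syn Grignard adduct becomes 2,3-cis.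

**Aromatic building blocks.** Aldehyde 5 and boronic acid 6 both come from iodide 3 through one batch of the arylmagnesium species 4; 3 comes from 1 via 2. The Grignard reagent 17, prepared once from 8 (made from 7), supplies ring B of both units. Imide 11 comes from 9 and 10.

## Alternatives that were turned down

**Alternative 1:** Upper ring C is cut at C3–C4 and at the O1–C2 acyl bond. In the forward direction an ortho-quinone methide, released from the diaryl carbinol A2, is trapped by a catalyst-bound two-carbon enolate that carries the future C3 benzyloxy group, under chiral carbene catalysis. This gives the cis-3,4-disubstituted lactone A1.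
- For: one catalytic step forms C3–C4, closes the ring and sets two stereocentres cis with enantiocontrol. On this point it is stronger than the chosen route, which needs several operations to set C4 and C3.
- Against: C2 is left at the carboxyl oxidation level. Ring B must be added to the lactone and the lactol reduced with 2,3-cis selectivity, while C3, now α to a carbonyl, can epimerise to the trans lactone under the basic conditions. The lower unit is present only as a silyloxyarene, so the whole lower pyran with three stereocentres must still be built next to an acid-sensitive, doubly benzylic C4.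
- Comparison: the chosen route sets C2 with ring B already in place and carries a complete lower unit through a closure that breaks no bond to a stereocentre; after it only deprotections remain.

**Alternative 2:** The lower pyran is cut at O1–C2 and C3–C4. The salicylaldehyde A4, which already contains the finished upper unit, is converted under acid into an alkoxy ortho-quinone methide that adds the Z-configured silylstyrene A5 to give A3.
- For: the lower ring and its three stereocentres form in one convergent step, with 2,3-cis coming from the alkene geometry. In step count for the lower ring it is clearly stronger than the sequence used here.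
- Against: the only stereochemical information is the remote upper triad, so the absolute sense of the new triad relative to the upper unit is not controlled. C3 arrives as a C–Si bond that must be oxidised in the presence of nine benzyl ethers, and the C4 methoxy group must be exchanged for hydroxyl at the most acid-labile carbon. The all-cis upper triad, the real problem, still has to be made to reach A4.
- Comparison: the chosen route gives up some convergence but sets each lower stereocentre by auxiliary or chelate control and puts its key step on the upper triad.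

**Alternative 3:** The lower pyran is cut at C4–C4a. The tethered aldehyde A7 cyclises under a boron Lewis acid by attack of lower ring A, para to its 7-benzyloxy group, to give A6 with a free C4 hydroxyl.
- For: A6 is one hydrogenolysis away from the target and needs no silicon, so the end game is shorter than the two steps used here.
- Against: the new benzylic alcohol is para to a benzyloxy group and can ionise again under the same Lewis acid, leading to elimination, epimerisation or oligomerisation. The doubly benzylic interflavan bond is also exposed to acid, and the 3,4-trans outcome is not assured. Making A7 needs a stereodefined aryl ether at a secondary benzylic carbon on a hindered phenol, and the upper triad must again be secured beforehand.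
- Comparison: both ring closures of the chosen route run under basic, non-ionising conditions that cannot scramble C4 of either unit.

Key step: step 24

## Route

Step 1
Reactants: 1 3-bromobenzene-1,2-diol (3-bromocatechol)
Product: 2 1,2-bis(benzyloxy)-3-bromobenzene
Conditions: BnBr (2.3 equiv), K2CO3, DMF, 60 °C
Reagents that add atoms: benzyl bromide, BrCc1ccccc1
Why: Williamson etherification of both phenols; benzyl is the global protecting group removed at the end by hydrogenolysis.

Step 2
Reactants: 2 1,2-bis(benzyloxy)-3-bromobenzene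
Product: 3 1,2-bis(benzyloxy)-3-bromo-4-iodobenzene
Conditions: N-iodosuccinimide (1.05 equiv), CF3CO2H (cat.), MeCN, 0 °C → rt
Reagents that add atoms: N-iodosuccinimide, O=C1CCC(=O)N1I
Why: Electrophilic aromatic iodination; the 1-benzyloxy group can lie in the ring plane and directs para, to C4 next to bromine, whereas the 2-benzyloxy group is twisted between two substituents and is a weak donor.

Step 3
Reactants: 3 1,2-bis(benzyloxy)-3-bromo-4-iodobenzene
Product: 4 [3,4-bis(benzyloxy)-2-bromophenyl]magnesium chloride (LiCl complex; one THF solution held at −40 °C and divided between steps 4 and 5)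
Conditions: i-PrMgCl·LiCl (1.05 equiv), THF, −40 °C
Reagents that add atoms: isopropylmagnesium chloride, CC(C)[Mg]Cl
Why: Iodine–magnesium exchange with the LiCl-activated Grignard reagent is far faster at C–I than at C–Br, and at −40 °C the ortho-bromo arylmagnesium species does not eliminate to the aryne; a single batch serves both the aldehyde and the boronic acid.

Step 4
Reactants: 4 [3,4-bis(benzyloxy)-2-bromophenyl]magnesium chloride (first portion of the cold solution)
Product: 5 3,4-bis(benzyloxy)-2-bromobenzaldehyde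
Conditions: DMF (2 equiv), THF, −40 → 0 °C; aq. NH4Cl
Reagents that add atoms: N,N-dimethylformamide, CN(C)C=O
Why: Bouveault formylation: the aryl Grignard reagent adds to DMF and the hemiaminal magnesium salt releases the aldehyde on aqueous work-up, with the C–Br bond intact.

Step 5
Reactants: 4 [3,4-bis(benzyloxy)-2-bromophenyl]magnesium chloride (second portion of the cold solution)
Product: 6 [3,4-bis(benzyloxy)-2-bromophenyl]boronic acid
Conditions: B(Oi-Pr)3 (2 equiv), THF, −40 → 0 °C; 1 M HCl
Reagents that add atoms: triisopropyl borate, CC(C)OB(OC(C)C)OC(C)C; water, O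
Why: Borylation of the Grignard reagent and acidic hydrolysis of the boronate ester give the boronic acid with the ortho bromine retained.

Step 6
Reactants: 7 4-bromobenzene-1,2-diol (4-bromocatechol)
Product: 8 1,2-bis(benzyloxy)-4-bromobenzene
Conditions: BnBr (2.3 equiv), K2CO3, DMF, 60 °C
Reagents that add atoms: benzyl bromide, BrCc1ccccc1
Why: Williamson etherification; 8 is the source of ring B of both units.

Step 7
Reactants: 9 (4R)-4-benzyl-1,3-oxazolidin-2-one; 10 (benzyloxy)acetyl chloride
Product: 11 (4R)-4-benzyl-3-[(benzyloxy)acetyl]-1,3-oxazolidin-2-one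
Conditions: n-BuLi, THF, −78 °C; then 10, −78 → 0 °C
Reagents that add atoms: none
Why: N-acylation of the lithiated oxazolidinone gives the glycolate imide for the Evans aldol.

Step 8
Reactants: 11 (4R)-4-benzyl-3-[(benzyloxy)acetyl]-1,3-oxazolidin-2-one; 5 3,4-bis(benzyloxy)-2-bromobenzaldehyde
Product: 13 (4R)-4-benzyl-3-[(2R,3S)-2-(benzyloxy)-3-[3,4-bis(benzyloxy)-2-bromophenyl]-3-hydroxypropanoyl]-1,3-oxazolidin-2-one, via boron enolate 12 (not isolated)
Conditions: Bu2BOTf (1.2 equiv), i-Pr2NEt (1.4 equiv), CH2Cl2, −78 → 0 °C; 5, −78 → 0 °C; pH 7 buffer, MeOH, H2O2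
Reagents that add atoms: none
Why: Evans syn aldol: the (Z)-boron enolate reacts through a chair Zimmerman–Traxler transition state on the face opposite the auxiliary's benzyl group, so the (R)-auxiliary should give the (2R,3S) syn adduct; this sets lower C3 and C4, and the syn relationship becomes 3,4-trans in the ring.

Step 9
Reactants: 13 the aldol adduct
Product: 14 (2R,3S)-2-(benzyloxy)-3-[3,4-bis(benzyloxy)-2-bromophenyl]-3-hydroxy-N-methoxy-N-methylpropanamide
Conditions: MeONHMe·HCl (3 equiv), AlMe3 (3 equiv), CH2Cl2/THF, −20 → 0 °C; aq. potassium sodium tartrate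
Reagents that add atoms: N,O-dimethylhydroxylamine hydrochloride, CNOC.Cl
Why: Aluminium amide transamination of the imide, assisted by the free β-hydroxyl, gives the Weinreb amide and returns auxiliary 9.

Step 10
Reactants: 14 the β-hydroxy Weinreb amide
Product: 15 (2R,3S)-2-(benzyloxy)-3-[3,4-bis(benzyloxy)-2-bromophenyl]-3-[(tert-butyldimethylsilyl)oxy]-N-methoxy-N-methylpropanamide
Conditions: TBSOTf (1.3 equiv), 2,6-lutidine, CH2Cl2, −78 → 0 °C
Reagents that add atoms: tert-butyldimethylsilyl trifluoromethanesulfonate, CC(C)(C)[Si](C)(C)OS(=O)(=O)C(F)(F)F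
Why: Silylation of the hindered benzylic alcohol; this oxygen becomes the lower C4 oxygen, whose silyl ether survives hydrogenolysis and does not chelate in step 13.

Step 11
Reactants: 15 the silylated Weinreb amide
Product: 16 (2R,3S)-2-(benzyloxy)-3-[3,4-bis(benzyloxy)-2-bromophenyl]-3-[(tert-butyldimethylsilyl)oxy]propanal
Conditions: i-Bu2AlH (1.5 equiv), THF, −78 °C; aq. potassium sodium tartrate
Reagents that add atoms: none
Why: Reduction of a Weinreb amide stops at the chelated tetrahedral intermediate, which releases the aldehyde on work-up without epimerising the α-benzyloxy centre.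

Step 12
Reactants: 8 1,2-bis(benzyloxy)-4-bromobenzene
Product: 17 [3,4-bis(benzyloxy)phenyl]magnesium bromide (about 0.5 M in THF, titrated and kept under Ar; the one batch is used in steps 13 and 23)
Conditions: Mg turnings (1.2 equiv), I2 (cat.), THF, 40 °C
Reagents that add atoms: magnesium, [Mg]
Why: Grignard reagent formation by direct insertion of magnesium into the aryl C–Br bond; the benzyl ethers are inert and the THF solution keeps under argon, so it is titrated before each use.

Step 13
Reactants: 16 the α-benzyloxy-β-silyloxy aldehyde; 17 [3,4-bis(benzyloxy)phenyl]magnesium bromide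
Product: 18 (1R,2S,3S)-2-(benzyloxy)-1-[3,4-bis(benzyloxy)phenyl]-3-[3,4-bis(benzyloxy)-2-bromophenyl]-3-[(tert-butyldimethylsilyl)oxy]propan-1-ol
Conditions: 16, MgBr2·OEt2 (2 equiv), CH2Cl2, −78 °C; then 17 (1.5 equiv, THF solution); aq. NH4Cl
Reagents that add atoms: none
Why: Cram-chelate addition: magnesium ties the aldehyde oxygen to the α-benzyloxy oxygen (the silyl ether does not chelate) and the aryl group attacks the face away from the bulky β-substituent, giving the 1,2-syn alcohol that sets lower C2.

Step 14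
Reactants: 18 the open-chain lower bromo alcohol
Product: 19 (2R,3S,4S)-3,7,8-tris(benzyloxy)-2-[3,4-bis(benzyloxy)phenyl]-4-[(tert-butyldimethylsilyl)oxy]chromane (2,3-cis, 3,4-trans; the lower flavan)
Conditions: CuI (copper monoiodide, 15 mol%), 3,4,7,8-tetramethyl-1,10-phenanthroline (30 mol%), Cs2CO3 (2 equiv), toluene (0.02 M), 110 °C, Ar
Reagents that add atoms: none
Why: Copper-catalysed intramolecular O-arylation (Ullmann–Buchwald etherification) of the secondary alkoxide with the ortho bromide closes lower ring C with retention at C2, so syn C2/C3 becomes 2,3-cis; a reversible 1,3-silyl shift would be harmless because only the C2 alkoxide can reach the bromide, and the step rehearses step 24.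

Step 15
Reactants: 19 the lower flavan
Product: 20 (2R,3S,4S)-3,7,8-tris(benzyloxy)-2-[3,4-bis(benzyloxy)phenyl]-6-bromo-4-[(tert-butyldimethylsilyl)oxy]chromane
Conditions: N-bromosuccinimide (1.0 equiv), CH2Cl2, −20 → 0 °C, dark
Reagents that add atoms: N-bromosuccinimide, O=C1CCC(=O)N1Br
Why: Electrophilic aromatic bromination at C6, which is para to the in-plane ring oxygen O1 and ortho to the 7-benzyloxy group and so doubly activated; C5 and ring B have only one effective donor each.

Step 16
Reactants: 20 the 6-bromo lower flavan; 21 (E)-3-(dimethylamino)prop-2-enal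
Product: 23 (E)-3-(LF)prop-2-enal, via aryllithium 22 (not isolated)
Conditions: n-BuLi (1.05 equiv), THF, −78 °C; 21 (1.5 equiv), −78 → −20 °C; AcOH/NaOAc buffer (pH 5), rt
Reagents that add atoms: none
Why: Bromine–lithium exchange, then 1,2-addition to the vinylogous formamide; mild acid eliminates dimethylamine through the conjugated iminium ion to give the (E)-enal (vinylogous Bouveault formylation).

Step 17
Reactants: 23 (E)-3-(LF)prop-2-enal; 6 [3,4-bis(benzyloxy)-2-bromophenyl]boronic acid
Product: 24 (3R)-3-[3,4-bis(benzyloxy)-2-bromophenyl]-3-(LF)propanal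
Conditions: 6 (2.5 equiv), [RhCl(C2H4)2]2 (2.5 mol%), (R,R)-Ph-bod* [(1R,4R)-2,5-diphenylbicyclo[2.2.2]octa-2,5-diene, 5.5 mol%], KOH (0.3 equiv), 1,4-dioxane/H2O (10:1), 40 °C
Reagents that add atoms: none
Why: Hayashi–Miyaura 1,4-addition: the aryl group on monovalent rhodium inserts the enal C=C on the face selected by the chiral diene, and the oxa-π-allyl rhodium species is protonated by water; this sets upper C4 under catalyst control, and diene ligands suppress 1,2-addition to the aldehyde.

Step 18
Reactants: 24 the 3,3-diarylpropanal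
Product: 26 (2R,3R)-2-(anilinooxy)-3-[3,4-bis(benzyloxy)-2-bromophenyl]-3-(LF)propan-1-ol, via anilinooxy aldehyde 25 (not isolated)
Conditions: nitrosobenzene (1.2 equiv, slow addition), L-proline (20 mol%), CHCl3, 4 °C; then NaBH4, EtOH, 0 °C
Reagents that add atoms: nitrosobenzene, O=Nc1ccccc1
Why: Proline-catalysed α-aminoxylation: the (E)-enamine attacks the oxygen of nitrosobenzene on the face fixed by hydrogen bonding to the carboxylic acid, so L-proline should give the (R) centre that becomes upper C3; the two similar aryl groups at C4 exert no bias, and in-situ reduction stabilises the product.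

Step 19
Reactants: 26 the anilinooxy alcohol
Product: 27 (2R,3R)-3-[3,4-bis(benzyloxy)-2-bromophenyl]-3-(LF)propane-1,2-diol
Conditions: Zn, AcOH, THF/EtOH, rt
Reagents that add atoms: none
Why: Reductive cleavage of the weak N–O bond; the aryl bromide, the benzyl ethers and the silyl ether are inert to zinc in acetic acid at room temperature.

Step 20
Reactants: 27 the 1,2-diol
Product: 28 (4R)-4-[(R)-[3,4-bis(benzyloxy)-2-bromophenyl](LF)methyl]-2-phenyl-1,3-dioxolane (both epimers at C2 of the dioxolane)
Conditions: PhCH(OMe)2 (1.5 equiv), pyridinium p-toluenesulfonate (cat.), CH2Cl2, rt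
Reagents that add atoms: benzaldehyde dimethyl acetal, COC(OC)c1ccccc1
Why: Acid-catalysed transacetalisation; the acetal carbon is lost as a stereocentre in the next step, so its configuration does not matter.

Step 21
Reactants: 28 the benzylidene acetal
Product: 29 (2R,3R)-2-(benzyloxy)-3-[3,4-bis(benzyloxy)-2-bromophenyl]-3-(LF)propan-1-ol
Conditions: i-Bu2AlH (4 equiv), CH2Cl2, −40 → 0 °C; aq. potassium sodium tartrate
Reagents that add atoms: none
Why: Regioselective reductive opening of a benzylidene acetal: aluminium binds the unhindered primary oxygen, that acetal C–O bond breaks and hydride quenches the oxocarbenium ion, leaving the benzyl group on the secondary oxygen.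

Step 22
Reactants: 29 the primary alcohol
Product: 30 (2R,3R)-2-(benzyloxy)-3-[3,4-bis(benzyloxy)-2-bromophenyl]-3-(LF)propanal
Conditions: Dess–Martin periodinane (1.3 equiv), NaHCO3, CH2Cl2, 0 °C → rt
Reagents that add atoms: none
Why: Buffered hypervalent iodine oxidation gives the α-benzyloxy aldehyde without epimerisation; it is used directly.

Step 23
Reactants: 30 the α-benzyloxy aldehyde; 17 [3,4-bis(benzyloxy)phenyl]magnesium bromide
Product: 31 (1R,2R,3R)-2-(benzyloxy)-1-[3,4-bis(benzyloxy)phenyl]-3-[3,4-bis(benzyloxy)-2-bromophenyl]-3-(LF)propan-1-ol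
Conditions: 30, MgBr2·OEt2 (2 equiv), CH2Cl2, −78 °C; then 17 (1.5 equiv, THF solution); aq. NH4Cl
Reagents that add atoms: none
Why: Cram-chelate addition: in the five-membered magnesium chelate the aryl group attacks the face opposite the diarylmethyl group, giving the 1,2-syn alcohol that sets upper C2; the steric Felkin preference of the bulky diarylmethyl group points to the same face, so the two models agree.

Step 24
Reactants: 31 the open-chain bromo alcohol with free C2 hydroxyl and benzylated C3 oxygen
Product: 32 (2R)-3,7,8-tris(benzyloxy)-2-[3,4-bis(benzyloxy)phenyl]-4-(LF)chromane (2,3-cis, 3,4-cis; the fully protected dimer)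
Conditions: CuI (copper monoiodide, 20 mol%), 3,4,7,8-tetramethyl-1,10-phenanthroline (40 mol%), Cs2CO3 (2 equiv), toluene (0.01 M), 110 °C, Ar
Reagents that add atoms: none
Why: Cs2CO3 deprotonates the C2 hydroxyl and the alkoxide binds the phenanthroline-ligated copper; this monovalent copper alkoxide inserts into the neighbouring C8a–Br bond to give a trivalent aryl copper alkoxide (a seven-membered cupracycle), and C–O reductive elimination forms O1–C8a and returns monovalent copper. The closest known reaction type is the Ullmann–Buchwald copper-catalysed etherification of aryl halides with secondary alcohols, in its intramolecular form leading to chromans. Upper ring C closes in a formally 6-exo-trig mode, the alkoxide oxygen attacking an sp2 carbon whose leaving bromide lies outside the new ring. No stereocentre is created: the C2–O bond is never broken, so C2 keeps its configuration, and the syn C2/C3 and the C3/C4 relationships of 31 become 2,3-cis and 3,4-cis in 32. Chemoselectivity for the C2 oxygen is secured by the benzyl ether on the C3 oxygen, which rules out the five-membered dihydrobenzofuran, and by the silyl ether on the lower C4 oxygen. Carbonate is too weak a base to remove the doubly benzylic C4 hydrogen or to trigger β-elimination of benzyloxide, so C3 and C4 are not at risk. Copper alkoxides do not readily undergo β-hydride elimination, which avoids the ketone and reduced-arene by-products typical of palladium with secondary alcohols. High dilution suppresses intermolecular etherification.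

Step 25
Reactants: 32 the fully protected dimer
Product: 33 (2R,3R,4R)-4-[(2R,3S,4S)-4-[(tert-butyldimethylsilyl)oxy]-2-(3,4-dihydroxyphenyl)-3,7,8-trihydroxychroman-6-yl]-2-(3,4-dihydroxyphenyl)chromane-3,7,8-triol
Conditions: H2 (1 atm), Pd(OH)2/C, THF/EtOAc (1:1), rt
Reagents that add atoms: none
Why: Hydrogenolysis of the ten benzyl ethers; the cyclic benzylic C2–O1 bonds are known to survive in flavan chemistry, the bulky silyl ether protects the lower benzylic C4–O bond, and a non-alcoholic solvent avoids premature desilylation.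

Step 26
Reactants: 33 the lower 4-O-silyl polyphenol
Product: 34 (2R,3R,4R)-2-(3,4-dihydroxyphenyl)-4-[(2R,3R,4S)-2-(3,4-dihydroxyphenyl)-3,4,7,8-tetrahydroxychroman-6-yl]chromane-3,7,8-triol (the target)
Conditions: HF·pyridine, pyridine, THF, 0 °C, Ar
Reagents that add atoms: none
Why: Fluoride-driven cleavage of the Si–O bond in a pyridine-buffered medium leaves the C4–O bond untouched and keeps the acidity below what ionises the benzylic alcohol; argon protects the catechols.

## Compound list

1 | 3-bromobenzene-1,2-diol | Oc1cccc(Br)c1O | starting material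
2 | 1,2-bis(benzyloxy)-3-bromobenzene | Brc1cccc(OCc9ccccc9)c1OCc9ccccc9 | intermediate
3 | 1,2-bis(benzyloxy)-3-bromo-4-iodobenzene | Ic1ccc(OCc9ccccc9)c(OCc9ccccc9)c1Br | intermediate
4 | [3,4-bis(benzyloxy)-2-bromophenyl]magnesium chloride (cold THF solution, LiCl complex) | Cl[Mg]c1ccc(OCc9ccccc9)c(OCc9ccccc9)c1Br | intermediate
5 | 3,4-bis(benzyloxy)-2-bromobenzaldehyde | O=Cc1ccc(OCc9ccccc9)c(OCc9ccccc9)c1Br | intermediate
6 | [3,4-bis(benzyloxy)-2-bromophenyl]boronic acid | OB(O)c1ccc(OCc9ccccc9)c(OCc9ccccc9)c1Br | intermediate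
7 | 4-bromobenzene-1,2-diol | Oc1ccc(Br)cc1O | starting material
8 | 1,2-bis(benzyloxy)-4-bromobenzene | Brc1ccc(OCc9ccccc9)c(OCc9ccccc9)c1 | intermediate
9 | (4R)-4-benzyl-1,3-oxazolidin-2-one | O=C1N[C@H](Cc2ccccc2)CO1 | starting material
10 | (benzyloxy)acetyl chloride | O=C(Cl)COCc1ccccc1 | starting material
11 | (4R)-4-benzyl-3-[(benzyloxy)acetyl]-1,3-oxazolidin-2-one | O=C(COCc9ccccc9)N1[C@H](Cc2ccccc2)COC1=O | intermediate
12 | dibutylboron (Z)-enolate of 11 | CCCCB(CCCC)O/C(N1[C@H](Cc2ccccc2)COC1=O)=C\OCc9ccccc9 | intermediate (not isolated)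
13 | (4R)-4-benzyl-3-[(2R,3S)-2-(benzyloxy)-3-[3,4-bis(benzyloxy)-2-bromophenyl]-3-hydroxypropanoyl]-1,3-oxazolidin-2-one | O=C([C@H](OCc9ccccc9)[C@@H](O)c1ccc(OCc9ccccc9)c(OCc9ccccc9)c1Br)N1[C@H](Cc2ccccc2)COC1=O | intermediate
14 | (2R,3S)-2-(benzyloxy)-3-[3,4-bis(benzyloxy)-2-bromophenyl]-3-hydroxy-N-methoxy-N-methylpropanamide | CON(C)C(=O)[C@H](OCc9ccccc9)[C@@H](O)c1ccc(OCc9ccccc9)c(OCc9ccccc9)c1Br | intermediate
15 | (2R,3S)-2-(benzyloxy)-3-[3,4-bis(benzyloxy)-2-bromophenyl]-3-[(tert-butyldimethylsilyl)oxy]-N-methoxy-N-methylpropanamide | CON(C)C(=O)[C@H](OCc9ccccc9)[C@@H](O[Si](C)(C)C(C)(C)C)c1ccc(OCc9ccccc9)c(OCc9ccccc9)c1Br | intermediate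
16 | (2R,3S)-2-(benzyloxy)-3-[3,4-bis(benzyloxy)-2-bromophenyl]-3-[(tert-butyldimethylsilyl)oxy]propanal | O=C[C@H](OCc9ccccc9)[C@@H](O[Si](C)(C)C(C)(C)C)c1ccc(OCc9ccccc9)c(OCc9ccccc9)c1Br | intermediate
17 | [3,4-bis(benzyloxy)phenyl]magnesium bromide (titrated THF solution) | Br[Mg]c1ccc(OCc9ccccc9)c(OCc9ccccc9)c1 | intermediate
18 | (1R,2S,3S)-2-(benzyloxy)-1-[3,4-bis(benzyloxy)phenyl]-3-[3,4-bis(benzyloxy)-2-bromophenyl]-3-[(tert-butyldimethylsilyl)oxy]propan-1-ol (1,2-syn, 2,3-syn) | c9ccccc9COc1ccc([C@@H](O)[C@H](OCc9ccccc9)[C@@H](O[Si](C)(C)C(C)(C)C)c2ccc(OCc9ccccc9)c(OCc9ccccc9)c2Br)cc1OCc9ccccc9 | intermediate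
19 | (2R,3S,4S)-3,7,8-tris(benzyloxy)-2-[3,4-bis(benzyloxy)phenyl]-4-[(tert-butyldimethylsilyl)oxy]chromane (2,3-cis, 3,4-trans) | c1cc2c(c(OCc9ccccc9)c1OCc9ccccc9)O[C@H](c1ccc(OCc9ccccc9)c(OCc9ccccc9)c1)[C@H](OCc9ccccc9)[C@H]2O[Si](C)(C)C(C)(C)C | intermediate
20 | 6-bromo derivative of 19 | Brc1cc2c(c(OCc9ccccc9)c1OCc9ccccc9)O[C@H](c1ccc(OCc9ccccc9)c(OCc9ccccc9)c1)[C@H](OCc9ccccc9)[C@H]2O[Si](C)(C)C(C)(C)C | intermediate
21 | (E)-3-(dimethylamino)prop-2-enal | CN(C)/C=C/C=O | starting material
22 | 6-lithio derivative of 19 | [Li]c1cc2c(c(OCc9ccccc9)c1OCc9ccccc9)O[C@H](c1ccc(OCc9ccccc9)c(OCc9ccccc9)c1)[C@H](OCc9ccccc9)[C@H]2O[Si](C)(C)C(C)(C)C | intermediate (not isolated)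
23 | (E)-3-(LF)prop-2-enal | O=C/C=C/c1cc2c(c(OCc9ccccc9)c1OCc9ccccc9)O[C@H](c1ccc(OCc9ccccc9)c(OCc9ccccc9)c1)[C@H](OCc9ccccc9)[C@H]2O[Si](C)(C)C(C)(C)C | intermediate
24 | (3R)-3-[3,4-bis(benzyloxy)-2-bromophenyl]-3-(LF)propanal | O=CC[C@H](c1cc2c(c(OCc9ccccc9)c1OCc9ccccc9)O[C@H](c1ccc(OCc9ccccc9)c(OCc9ccccc9)c1)[C@H](OCc9ccccc9)[C@H]2O[Si](C)(C)C(C)(C)C)c1ccc(OCc9ccccc9)c(OCc9ccccc9)c1Br | intermediate
25 | (2R,3R)-2-(anilinooxy)-3-[3,4-bis(benzyloxy)-2-bromophenyl]-3-(LF)propanal | O=C[C@H](ONc3ccccc3)[C@H](c1cc2c(c(OCc9ccccc9)c1OCc9ccccc9)O[C@H](c1ccc(OCc9ccccc9)c(OCc9ccccc9)c1)[C@H](OCc9ccccc9)[C@H]2O[Si](C)(C)C(C)(C)C)c1ccc(OCc9ccccc9)c(OCc9ccccc9)c1Br | intermediate (not isolated)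
26 | (2R,3R)-2-(anilinooxy)-3-[3,4-bis(benzyloxy)-2-bromophenyl]-3-(LF)propan-1-ol | OC[C@H](ONc3ccccc3)[C@H](c1cc2c(c(OCc9ccccc9)c1OCc9ccccc9)O[C@H](c1ccc(OCc9ccccc9)c(OCc9ccccc9)c1)[C@H](OCc9ccccc9)[C@H]2O[Si](C)(C)C(C)(C)C)c1ccc(OCc9ccccc9)c(OCc9ccccc9)c1Br | intermediate
27 | (2R,3R)-3-[3,4-bis(benzyloxy)-2-bromophenyl]-3-(LF)propane-1,2-diol | OC[C@H](O)[C@H](c1cc2c(c(OCc9ccccc9)c1OCc9ccccc9)O[C@H](c1ccc(OCc9ccccc9)c(OCc9ccccc9)c1)[C@H](OCc9ccccc9)[C@H]2O[Si](C)(C)C(C)(C)C)c1ccc(OCc9ccccc9)c(OCc9ccccc9)c1Br | intermediate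
28 | (4R)-4-[(R)-[3,4-bis(benzyloxy)-2-bromophenyl](LF)methyl]-2-phenyl-1,3-dioxolane (acetal carbon unspecified) | c3ccccc3C1OC[C@H](O1)[C@H](c1cc2c(c(OCc9ccccc9)c1OCc9ccccc9)O[C@H](c1ccc(OCc9ccccc9)c(OCc9ccccc9)c1)[C@H](OCc9ccccc9)[C@H]2O[Si](C)(C)C(C)(C)C)c1ccc(OCc9ccccc9)c(OCc9ccccc9)c1Br | intermediate
29 | (2R,3R)-2-(benzyloxy)-3-[3,4-bis(benzyloxy)-2-bromophenyl]-3-(LF)propan-1-ol | OC[C@H](OCc9ccccc9)[C@H](c1cc2c(c(OCc9ccccc9)c1OCc9ccccc9)O[C@H](c1ccc(OCc9ccccc9)c(OCc9ccccc9)c1)[C@H](OCc9ccccc9)[C@H]2O[Si](C)(C)C(C)(C)C)c1ccc(OCc9ccccc9)c(OCc9ccccc9)c1Br | intermediate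
30 | (2R,3R)-2-(benzyloxy)-3-[3,4-bis(benzyloxy)-2-bromophenyl]-3-(LF)propanal | O=C[C@H](OCc9ccccc9)[C@H](c1cc2c(c(OCc9ccccc9)c1OCc9ccccc9)O[C@H](c1ccc(OCc9ccccc9)c(OCc9ccccc9)c1)[C@H](OCc9ccccc9)[C@H]2O[Si](C)(C)C(C)(C)C)c1ccc(OCc9ccccc9)c(OCc9ccccc9)c1Br | intermediate
31 | (1R,2R,3R)-2-(benzyloxy)-1-[3,4-bis(benzyloxy)phenyl]-3-[3,4-bis(benzyloxy)-2-bromophenyl]-3-(LF)propan-1-ol (1,2-syn) | c9ccccc9COc1ccc([C@@H](O)[C@H](OCc9ccccc9)[C@H](c2cc3c(c(OCc9ccccc9)c2OCc9ccccc9)O[C@H](c2ccc(OCc9ccccc9)c(OCc9ccccc9)c2)[C@H](OCc9ccccc9)[C@H]3O[Si](C)(C)C(C)(C)C)c2ccc(OCc9ccccc9)c(OCc9ccccc9)c2Br)cc1OCc9ccccc9 | intermediate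
32 | (2R)-3,7,8-tris(benzyloxy)-2-[3,4-bis(benzyloxy)phenyl]-4-(LF)chromane (2,3-cis, 3,4-cis) | c9ccccc9COc1ccc([C@H]2Oc3c(ccc(OCc9ccccc9)c3OCc9ccccc9)[C@@H](c3cc4c(c(OCc9ccccc9)c3OCc9ccccc9)O[C@H](c3ccc(OCc9ccccc9)c(OCc9ccccc9)c3)[C@H](OCc9ccccc9)[C@H]4O[Si](C)(C)C(C)(C)C)[C@H]2OCc9ccccc9)cc1OCc9ccccc9 | intermediate
33 | (2R,3R,4R)-4-[(2R,3S,4S)-4-[(tert-butyldimethylsilyl)oxy]-2-(3,4-dihydroxyphenyl)-3,7,8-trihydroxychroman-6-yl]-2-(3,4-dihydroxyphenyl)chromane-3,7,8-triol | Oc1ccc([C@H]2Oc3c(ccc(O)c3O)[C@@H](c3cc4c(c(O)c3O)O[C@H](c3ccc(O)c(O)c3)[C@H](O)[C@H]4O[Si](C)(C)C(C)(C)C)[C@H]2O)cc1O | intermediate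
34 | (2R,3R,4R)-2-(3,4-dihydroxyphenyl)-4-[(2R,3R,4S)-2-(3,4-dihydroxyphenyl)-3,4,7,8-tetrahydroxychroman-6-yl]chromane-3,7,8-triol | Oc1ccc([C@H]2Oc3c(ccc(O)c3O)[C@@H](c3cc4c(c(O)c3O)O[C@H](c3ccc(O)c(O)c3)[C@H](O)[C@H]4O)[C@H]2O)cc1O | target

## Step count and risk

Total: 26 steps. Longest linear sequence: 22 steps (1 to 4, 8 to 11, then 13 to 26).

**Step 24 (key step).** The C–Br bond lies between a benzyloxy group and the crowded C4 on an electron-rich ring, so insertion of copper may be slow. Hydrodebromination and intermolecular etherification could then overtake ring closure. Fallback, starting from 31 and returning at 32: the closure is turned around so that a phenol oxygen attacks C2 with inversion. 31 is oxidised with Dess–Martin periodinane to the α-benzyloxy ketone F1. Zn(BH4)2 reduces this through the zinc chelate to the 1,2-anti alcohol F2. The bromide is exchanged for hydroxyl (NaH, then t-BuLi at −78 °C, B(OMe)3, then H2O2/NaOH) to give the phenol F3. An intramolecular Mitsunobu reaction (PPh3, diisopropyl azodicarboxylate) closes O1–C2 with inversion, giving 32.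

**Step 14.** This is the same process on 18, with the added possibility that the silyl group wanders to the C2 oxygen and slows the closure. Fallback, from 18 back to 19, by the same inversion logic: oxidation to the ketone F4, Zn(BH4)2 reduction to the anti alcohol F5, bromine-to-hydroxyl exchange as above to the phenol F6, and Mitsunobu closure to 19.

**Step 17.** Protodeboronation of the ortho-bromo boronic acid 6 may outrun its transmetalation to rhodium, and 1,2-addition to the aldehyde may compete. Fallback, from 20 and 5 back to 24: the roles of the two rings are exchanged. 20 is lithiated and borylated (n-BuLi, B(Oi-Pr)3, dilute acid) to the lower flavan-6-boronic acid F7. 5 is homologated with Ph3P=CHCHO to the bromo enal F8. The same rhodium catalyst with the (S,S) ligand joins F7 and F8 to give 24. The bromine then sits on the acceptor, and the transmetalating partner carries only an ortho alkoxy group.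

**Step 18.** Enamine formation from the hindered β,β-diaryl aldehyde may be slow, while nitrosobenzene is lost to self-condensation and to attack at nitrogen; this costs a late intermediate. Fallback, from 24 back to 27, by auxiliary control: Pinnick oxidation (NaClO2, NaH2PO4, 2-methyl-2-butene) gives the acid F9. Acylation of the lithium salt of 9 through the pivalic mixed anhydride gives the imide F10. NaN(SiMe3)2 followed by 2-(phenylsulfonyl)-3-phenyloxaziridine hydroxylates the sodium enolate opposite the auxiliary's benzyl group to give the α-hydroxy imide F11. LiBH4 then releases diol 27.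

**Step 15.** Site selectivity may be lost, with bromination of ring B of 19 or at C5. Fallback, from 19 back to 23: a weaker, more discriminating electrophile is used. Vilsmeier–Haack formylation (POCl3, DMF, then aq. NaOAc) reacts only with the doubly activated C6 and gives the lower flavan-6-carbaldehyde F12. Wittig homologation with Ph3P=CHCHO gives 23, bypassing 20.

**Step 26.** Once the 7-hydroxyl is free, even weak acid can ionise the lower benzylic C4–O bond, leading to epimerisation or self-condensation, and the catechols oxidise readily. Fallback, from 32 back to 34: the order is reversed. Bu4NF in THF removes the silyl group while all phenols are still benzylated, giving the deca-O-benzyl dimer F13. Neutral hydrogenolysis over Pd(OH)2/C, stopped as soon as the benzyl ethers are gone, gives 34.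

## Further compounds

F1 | step 24 | (2R,3R)-2-(benzyloxy)-1-[3,4-bis(benzyloxy)phenyl]-3-[3,4-bis(benzyloxy)-2-bromophenyl]-3-(LF)propan-1-one | c9ccccc9COc1ccc(C(=O)[C@H](OCc9ccccc9)[C@H](c2cc3c(c(OCc9ccccc9)c2OCc9ccccc9)O[C@H](c2ccc(OCc9ccccc9)c(OCc9ccccc9)c2)[C@H](OCc9ccccc9)[C@H]3O[Si](C)(C)C(C)(C)C)c2ccc(OCc9ccccc9)c(OCc9ccccc9)c2Br)cc1OCc9ccccc9
F2 | step 24 | C1 epimer of 31 (1,2-anti alcohol) | c9ccccc9COc1ccc([C@H](O)[C@H](OCc9ccccc9)[C@H](c2cc3c(c(OCc9ccccc9)c2OCc9ccccc9)O[C@H](c2ccc(OCc9ccccc9)c(OCc9ccccc9)c2)[C@H](OCc9ccccc9)[C@H]3O[Si](C)(C)C(C)(C)C)c2ccc(OCc9ccccc9)c(OCc9ccccc9)c2Br)cc1OCc9ccccc9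
F3 | step 24 | phenol from F2 (hydroxyl in place of bromine) | c9ccccc9COc1ccc([C@H](O)[C@H](OCc9ccccc9)[C@H](c2cc3c(c(OCc9ccccc9)c2OCc9ccccc9)O[C@H](c2ccc(OCc9ccccc9)c(OCc9ccccc9)c2)[C@H](OCc9ccccc9)[C@H]3O[Si](C)(C)C(C)(C)C)c2ccc(OCc9ccccc9)c(OCc9ccccc9)c2O)cc1OCc9ccccc9
F4 | step 14 | (2R,3S)-2-(benzyloxy)-1-[3,4-bis(benzyloxy)phenyl]-3-[3,4-bis(benzyloxy)-2-bromophenyl]-3-[(tert-butyldimethylsilyl)oxy]propan-1-one | c9ccccc9COc1ccc(C(=O)[C@H](OCc9ccccc9)[C@@H](O[Si](C)(C)C(C)(C)C)c2ccc(OCc9ccccc9)c(OCc9ccccc9)c2Br)cc1OCc9ccccc9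
F5 | step 14 | C1 epimer of 18 (1,2-anti alcohol) | c9ccccc9COc1ccc([C@H](O)[C@H](OCc9ccccc9)[C@@H](O[Si](C)(C)C(C)(C)C)c2ccc(OCc9ccccc9)c(OCc9ccccc9)c2Br)cc1OCc9ccccc9
F6 | step 14 | phenol from F5 (hydroxyl in place of bromine) | c9ccccc9COc1ccc([C@H](O)[C@H](OCc9ccccc9)[C@@H](O[Si](C)(C)C(C)(C)C)c2ccc(OCc9ccccc9)c(OCc9ccccc9)c2O)cc1OCc9ccccc9
F7 | step 17 | (LF)boronic acid | OB(O)c1cc2c(c(OCc9ccccc9)c1OCc9ccccc9)O[C@H](c1ccc(OCc9ccccc9)c(OCc9ccccc9)c1)[C@H](OCc9ccccc9)[C@H]2O[Si](C)(C)C(C)(C)C
F8 | step 17 | (E)-3-[3,4-bis(benzyloxy)-2-bromophenyl]prop-2-enal | O=C/C=C/c1ccc(OCc9ccccc9)c(OCc9ccccc9)c1Br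
F9 | step 18 | (3R)-3-[3,4-bis(benzyloxy)-2-bromophenyl]-3-(LF)propanoic acid | OC(=O)C[C@H](c1cc2c(c(OCc9ccccc9)c1OCc9ccccc9)O[C@H](c1ccc(OCc9ccccc9)c(OCc9ccccc9)c1)[C@H](OCc9ccccc9)[C@H]2O[Si](C)(C)C(C)(C)C)c1ccc(OCc9ccccc9)c(OCc9ccccc9)c1Br
F10 | step 18 | (4R)-4-benzyl-3-[(3R)-3-[3,4-bis(benzyloxy)-2-bromophenyl]-3-(LF)propanoyl]-1,3-oxazolidin-2-one | O=C(C[C@H](c1cc2c(c(OCc9ccccc9)c1OCc9ccccc9)O[C@H](c1ccc(OCc9ccccc9)c(OCc9ccccc9)c1)[C@H](OCc9ccccc9)[C@H]2O[Si](C)(C)C(C)(C)C)c1ccc(OCc9ccccc9)c(OCc9ccccc9)c1Br)N1[C@H](Cc2ccccc2)COC1=O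
F11 | step 18 | (4R)-4-benzyl-3-[(2R,3R)-3-[3,4-bis(benzyloxy)-2-bromophenyl]-2-hydroxy-3-(LF)propanoyl]-1,3-oxazolidin-2-one | O=C([C@H](O)[C@H](c1cc2c(c(OCc9ccccc9)c1OCc9ccccc9)O[C@H](c1ccc(OCc9ccccc9)c(OCc9ccccc9)c1)[C@H](OCc9ccccc9)[C@H]2O[Si](C)(C)C(C)(C)C)c1ccc(OCc9ccccc9)c(OCc9ccccc9)c1Br)N1[C@H](Cc2ccccc2)COC1=O
F12 | step 15 | 6-formyl derivative of 19 | O=Cc1cc2c(c(OCc9ccccc9)c1OCc9ccccc9)O[C@H](c1ccc(OCc9ccccc9)c(OCc9ccccc9)c1)[C@H](OCc9ccccc9)[C@H]2O[Si](C)(C)C(C)(C)C
F13 | step 26 | deca-O-benzyl dimer with free lower 4-hydroxyl | c9ccccc9COc1ccc([C@H]2Oc3c(ccc(OCc9ccccc9)c3OCc9ccccc9)[C@@H](c3cc4c(c(OCc9ccccc9)c3OCc9ccccc9)O[C@H](c3ccc(OCc9ccccc9)c(OCc9ccccc9)c3)[C@H](OCc9ccccc9)[C@H]4O)[C@H]2OCc9ccccc9)cc1OCc9ccccc9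
A1 | alternative 1 | cis-3-benzyloxy-4-aryl-7,8-bis(benzyloxy)chroman-2-one | O=C1Oc2c(ccc(OCc9ccccc9)c2OCc9ccccc9)[C@@H](c2ccc(O[Si](C(C)C)(C(C)C)C(C)C)c(OCc9ccccc9)c2OCc9ccccc9)[C@H]1OCc9ccccc9
A2 | alternative 1 | [3,4-bis(benzyloxy)-2-hydroxyphenyl][2,3-bis(benzyloxy)-4-(triisopropylsilyloxy)phenyl]methanol | OC(c1ccc(OCc9ccccc9)c(OCc9ccccc9)c1O)c1ccc(O[Si](C(C)C)(C(C)C)C(C)C)c(OCc9ccccc9)c1OCc9ccccc9
A3 | alternative 2 | protected dimer with lower 3-(benzyldimethylsilyl) and 4-methoxy groups | c9ccccc9COc1ccc([C@H]2Oc3c(ccc(OCc9ccccc9)c3OCc9ccccc9)[C@@H](c3cc4c(c(OCc9ccccc9)c3OCc9ccccc9)O[C@H](c3ccc(OCc9ccccc9)c(OCc9ccccc9)c3)[C@H]([Si](C)(C)Cc9ccccc9)[C@H]4OC)[C@H]2OCc9ccccc9)cc1OCc9ccccc9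
A4 | alternative 2 | protected upper flavan carrying a 2,3-bis(benzyloxy)-5-formyl-4-hydroxyphenyl group at C4 | c9ccccc9COc1ccc([C@H]2Oc3c(ccc(OCc9ccccc9)c3OCc9ccccc9)[C@@H](c3cc(C=O)c(O)c(OCc9ccccc9)c3OCc9ccccc9)[C@H]2OCc9ccccc9)cc1OCc9ccccc9
A5 | alternative 2 | (Z)-benzyl[2-[3,4-bis(benzyloxy)phenyl]ethenyl]dimethylsilane | C[Si](C)(Cc9ccccc9)/C=C\c1ccc(OCc9ccccc9)c(OCc9ccccc9)c1
A6 | alternative 3 | deca-O-benzyl dimer with free lower 4-hydroxyl | c9ccccc9COc1ccc([C@H]2Oc3c(ccc(OCc9ccccc9)c3OCc9ccccc9)[C@@H](c3cc4c(c(OCc9ccccc9)c3OCc9ccccc9)O[C@H](c3ccc(OCc9ccccc9)c(OCc9ccccc9)c3)[C@H](OCc9ccccc9)[C@H]4O)[C@H]2OCc9ccccc9)cc1OCc9ccccc9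
A7 | alternative 3 | protected upper flavan whose C4 aryl group carries the open lower chain as an aryl ether aldehyde | c9ccccc9COc1ccc([C@H]2Oc3c(ccc(OCc9ccccc9)c3OCc9ccccc9)[C@@H](c3ccc(O[C@H](c4ccc(OCc9ccccc9)c(OCc9ccccc9)c4)[C@H](OCc9ccccc9)C=O)c(OCc9ccccc9)c3OCc9ccccc9)[C@H]2OCc9ccccc9)cc1OCc9ccccc9
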